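The numbers in the tables were computed from invented constants.

The amount of target in the zeta run climbs to a top and then falls, so what I watch on a repeat is how high that top stands for each molar of second reagent.

in all of them: substrate 1.5 M; gas 200 mM (held)

| charge | second reagent | remark | time |
|---|---|---|---|
| beta | 1.8 M | the very flask that is asked about, followed so far |  |
| zeta | 2.7 M | run made earlier |  |
| flask | 1.80 M |  | 2.0 h |

| run | time / min | target / % |
|---|---|---|
| beta | 2.00 | 0 |
| beta | 5.00 | 0.3 |
| beta | 10.0 | 0.5 |
| beta | 15.0 | 0.5 |
| beta | 20.0 | 2.1 |
| zeta | 25.0 | 3.7 |
| zeta | 50.0 | 8.2 |
| zeta | 80.0 | 10.3 |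
| zeta | 90.0 | 10.2 |
| zeta | 120 | 9.5 |

(each reading ± 0.5 percentage points)

- time up to 2.0 h at which target stands highest
- the amount of target, in percent of the substrate charged, at that time

The beta and zeta runs differ in their charge of second reagent. Beta's mean rate up to 20.0 min over zeta's up to 25.0 min is 0.709, and the charges stand at 0.667, so I take the making of target as first order in second reagent. Zeta's readings stop rising near 80.0 min, and at a top the making and the loss of target are equal. I assume that the loss does not depend on second reagent, so the top should scale with the charge. Zeta's highest reading over its charge is 0.0381 M⁻¹, and I carry this as the top height per molar. For the flask it gives 6.87%, and I expect the top near zeta's time, 1.42 h.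

The forecast says 9% at 1.8 h, leaning to the case in which “beta is simply zeta slowed 1.5-fold”. My reckoning is lower in height and earlier.

The flask gives 8.15% at 1.50 h.

    substrate + partner → intermediate (k = 0.00140 M⁻¹ s⁻¹)
    second reagent + intermediate → target (k = 1.10 × 10⁻⁴ M⁻¹ s⁻¹)
    partner + target → over-reaction product (k = 0.00450 M⁻¹ s⁻¹)
    gas ⇌ partner, rate k4*(csat - [partner]) (kL = 0.00940 s⁻¹)

The flask's height per molar is 0.0453 M⁻¹, more than zeta's reading gave. At its top, target's loss is pseudo-first-order in target, with partner at 0.178 M. Setting making equal to loss, with intermediate at 43.4% and second reagent at 76.0% of its charge, puts target at 8.15%. So at the flask's top, the height per molar goes with intermediate over partner and with the part of second reagent left.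

In the neighbour flask with 0.72 M of second reagent, the carried height gives 2.74%. The computed top is 3.97%, which is 0.0551 M⁻¹, with intermediate at 63.6% at the end against 42.6% in the flask.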